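**Retrosynthetic overview**
- The butenolide is closed last, by lactonisation of the tertiary alcohol onto an α-keto ester that is unmasked by ozonolysis of an ethylidene ester.
- Key step: the quaternary carbinol carbon and its bond to the aryl-bearing carbon come from an Ireland–Claisen [3,3] rearrangement of an allylic α-benzyloxy ester; the carbinol centre of methyl (R)-3-hydroxybutanoate is relayed to the quaternary centre.
- The allylic alcohol (fragment B) comes from aldol condensation of silylated methyl (R)-3-hydroxybutanoate with 4-(benzyloxy)benzaldehyde.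
- The acid (fragment A) comes from two copper-catalysed openings of methyl (S)-glycidate by arylmetals derived from 4-bromo-2-iodophenol; the first arm, after MeMgBr addition and acid treatment, closes the chroman ring and carries the chromanol centre.
- Ring order: chroman pyran ring first (step 3), butenolide ring last (step 11); both benzene rings are bought.

Assumption: reagents added in succession to one flask without isolation count as one step; the target descriptors read from the SMILES are (R) at the lactone quaternary carbon and (S) at the chromanol carbon.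

Step 1
Reactants: 1 4-bromo-2-iodophenol
Product: 2 4-bromo-2-iodo-1-(methoxymethoxy)benzene
Conditions: MOMCl, iPr2NEt, CH2Cl2, 0 °C → rt
Reagents that add atoms: chloromethyl methyl ether (MOMCl), COCCl
Why: Williamson-type O-alkylation of the phenoxide installs the methoxymethyl acetal, which tolerates and assists the ortho-magnesiation of step 2.

Step 2
Reactants: 2 4-bromo-2-iodo-1-(methoxymethoxy)benzene; 3 methyl (2S)-oxirane-2-carboxylate
Product: 6 (2S)-1-[5-bromo-2-(methoxymethoxy)phenyl]-3-methylbutane-2,3-diol, via arylmagnesium chloride 4 (not isolated), via chloromagnesium alkoxide of the lactate ester 5 (not isolated)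
Conditions: iPrMgCl·LiCl, THF, −20 °C; CuBr·SMe2 (10 mol %), 3, −30 → 0 °C; MeMgBr (3.5 equiv), 0 °C → rt; H2O
Reagents that add atoms: methylmagnesium bromide, C[Mg]Br
Why: Knochel iodine–magnesium exchange is selective for the iodide ortho to the acetal oxygen, copper-catalysed SN2 opening of the epoxide at its CH2 terminus leaves the purchased (S)-carbinol centre untouched, and double Grignard addition of MeMgBr to the ester then builds the gem-dimethyl carbinol.

Step 3
Reactants: 6 (2S)-1-[5-bromo-2-(methoxymethoxy)phenyl]-3-methylbutane-2,3-diol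
Product: 8 (3S)-6-bromo-2,2-dimethyl-3,4-dihydro-2H-chromen-3-ol, via phenol triol 7 (not isolated)
Conditions: 3 M HCl, MeOH, 50 °C; then TsOH·H2O (10 mol %), PhMe, 80 °C
Reagents that add atoms: none
Why: Acidic acetal cleavage frees the phenol and SN1 cycloetherification through the tertiary carbocation closes the six-membered ether without breaking a bond at the secondary carbinol carbon, so the (S) centre is retained.

Step 4
Reactants: 8 (3S)-6-bromo-2,2-dimethyl-3,4-dihydro-2H-chromen-3-ol; 3 methyl (2S)-oxirane-2-carboxylate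
Product: 11 methyl (2S)-2-hydroxy-3-[(3S)-3-hydroxy-2,2-dimethyl-3,4-dihydro-2H-chromen-6-yl]propanoate, via dilithio species 9 (not isolated), via arylmagnesium bromide 10 (not isolated)
Conditions: t-BuLi (3.1 equiv), THF, −78 °C; MgBr2·OEt2, −78 → −40 °C; CuBr·SMe2 (10 mol %), 3, −40 → 0 °C; H2O
Reagents that add atoms: none
Why: Bromine–lithium exchange, transmetalation to magnesium and copper-catalysed SN2 epoxide opening at CH2 attach the lactate arm para to the ring oxygen; its (2S) centre comes unchanged from the glycidate and is erased in step 9.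

Step 5
Reactants: 11 methyl (2S)-2-hydroxy-3-[(3S)-3-hydroxy-2,2-dimethyl-3,4-dihydro-2H-chromen-6-yl]propanoate
Product: 13 (2S)-2-(benzyloxy)-3-[(3S)-3-(benzyloxy)-2,2-dimethyl-3,4-dihydro-2H-chromen-6-yl]propanoic acid, via dibenzyl ether methyl ester 12 (not isolated)
Conditions: NaH, BnBr, THF/DMF, 0 °C → rt; then LiOH, H2O/MeOH, rt; 1 M HCl
Reagents that add atoms: benzyl bromide, BrCc1ccccc1; lithium hydroxide, [Li+].[OH-]
Why: Double Williamson etherification protects both hydroxyls as benzyl ethers (the α-benzyloxy group later enforces a chelated enolate) and saponification in the same flask liberates the acid; epimerisation at C2 is harmless because that centre is planarised in step 9.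

Step 6
Reactants: 14 methyl (3R)-3-hydroxybutanoate
Product: 15 methyl (3R)-3-[(triethylsilyl)oxy]butanoate
Conditions: Et3SiCl, imidazole, CH2Cl2, 0 °C → rt
Reagents that add atoms: chlorotriethylsilane, CC[Si](Cl)(CC)CC
Why: Silylation blocks the purchased (R)-carbinol so that only the aldol hydroxyl can be activated in step 7; the stereocentre is not touched.

Step 7
Reactants: 15 methyl (3R)-3-[(triethylsilyl)oxy]butanoate; 16 4-(benzyloxy)benzaldehyde
Product: 21 methyl (2E)-3-[4-(benzyloxy)phenyl]-2-[(1R)-1-hydroxyethyl]prop-2-enoate, via lithium enolate 17 (not isolated), via lithium aldolate 18 (not isolated), via mesylate 19 (not isolated), via triethylsilyl ether 20 (not isolated)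
Conditions: LiN(iPr)2, THF, −78 °C; 16; MsCl, −78 → 0 °C; DBU, 0 °C → rt; then AcOH/THF/H2O (3:1:1), rt
Reagents that add atoms: none
Why: Aldol addition of the ester enolate, mesylation and E1cB elimination (aldol condensation) give the thermodynamically preferred (E)-cinnamate because only the mesylate is a leaving group, and mild acid then removes the silyl ether without touching the (R)-carbinol centre.

Step 8
Reactants: 13 (2S)-2-(benzyloxy)-3-[(3S)-3-(benzyloxy)-2,2-dimethyl-3,4-dihydro-2H-chromen-6-yl]propanoic acid; 21 methyl (2E)-3-[4-(benzyloxy)phenyl]-2-[(1R)-1-hydroxyethyl]prop-2-enoate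
Product: 22 (2R,3E)-4-[4-(benzyloxy)phenyl]-3-(methoxycarbonyl)but-3-en-2-yl (2S)-2-(benzyloxy)-3-[(3S)-3-(benzyloxy)-2,2-dimethyl-3,4-dihydro-2H-chromen-6-yl]propanoate
Conditions: EDC·HCl, DMAP, CH2Cl2, 0 °C → rt
Reagents that add atoms: none
Why: Steglich esterification joins fragments A and B through the carbinol oxygen, with retention at the (R)-carbinol carbon.

Step 9
Reactants: 22 (2R,3E)-4-[4-(benzyloxy)phenyl]-3-(methoxycarbonyl)but-3-en-2-yl (2S)-2-(benzyloxy)-3-[(3S)-3-(benzyloxy)-2,2-dimethyl-3,4-dihydro-2H-chromen-6-yl]propanoate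
Product: 26 dimethyl (2R,3R,4Z)-2-(benzyloxy)-3-[4-(benzyloxy)phenyl]-2-{[(3S)-3-(benzyloxy)-2,2-dimethyl-3,4-dihydro-2H-chromen-6-yl]methyl}-4-ethylidenepentanedioate, via silyl ketene acetal 23 (not isolated), via trimethylsilyl ester 24 (not isolated), via carboxylic acid 25 (not isolated)
Conditions: LiN(SiMe3)2, Me3SiCl, Et3N, THF, −78 → 45 °C; then MeOH; Me3SiCHN2, PhMe/MeOH, 0 °C
Reagents that add atoms: (trimethylsilyl)diazomethane, C[Si](C)(C)C=[N+]=[N-]
Why: Ireland–Claisen [3,3]-sigmatropic rearrangement, in which the chelation-controlled (Z)-silyl ketene acetal reacts through a chair transition state with the carbinol methyl equatorial and the cis-aryl group axial, forms the C–C bond to the aryl-bearing carbon and transfers the (R)-carbinol chirality to the (R) quaternary centre (the adjacent benzylic centre and the (Z)-ethylidene follow from the same chair), after which the liberated acid is methylated with Me3SiCHN2.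

Step 10
Reactants: 26 dimethyl (2R,3R,4Z)-2-(benzyloxy)-3-[4-(benzyloxy)phenyl]-2-{[(3S)-3-(benzyloxy)-2,2-dimethyl-3,4-dihydro-2H-chromen-6-yl]methyl}-4-ethylidenepentanedioate
Product: 28 dimethyl (2R,3S)-2-(benzyloxy)-3-[4-(benzyloxy)phenyl]-2-{[(3S)-3-(benzyloxy)-2,2-dimethyl-3,4-dihydro-2H-chromen-6-yl]methyl}-4-oxopentanedioate, via ozonide 27 (not isolated)
Conditions: O3, CH2Cl2, −78 °C; PPh3, −78 °C → rt
Reagents that add atoms: ozone, [O-][O+]=O
Why: Ozonolysis cleaves the ethylidene double bond, which at −78 °C should react faster than the aryl ethers, and reductive work-up of the ozonide gives the α-keto ester without involving the quaternary centre.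

Step 11
Reactants: 28 dimethyl (2R,3S)-2-(benzyloxy)-3-[4-(benzyloxy)phenyl]-2-{[(3S)-3-(benzyloxy)-2,2-dimethyl-3,4-dihydro-2H-chromen-6-yl]methyl}-4-oxopentanedioate
Product: 30 methyl (2R)-4-hydroxy-2-{[(3S)-3-hydroxy-2,2-dimethyl-3,4-dihydro-2H-chromen-6-yl]methyl}-3-(4-hydroxyphenyl)-5-oxo-2,5-dihydrofuran-2-carboxylate, via triol keto diester 29 (not isolated)
Conditions: H2 (1 atm), Pd(OH)2/C, EtOAc/MeOH, rt; then TsOH·H2O (cat.), CH2Cl2, rt
Reagents that add atoms: none
Why: Hydrogenolysis removes the three benzyl ethers and acid-catalysed lactonisation (intramolecular transesterification) of the tertiary hydroxyl onto the α-keto ester closes the five-membered ring, whose keto lactone tautomerises to the aryl-conjugated enol, erasing the benzylic centre and leaving the (R) quaternary and (S) chromanol centres untouched.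

**Compound list**
1 | 4-bromo-2-iodophenol | Oc1ccc(Br)cc1I | starting material
2 | 4-bromo-2-iodo-1-(methoxymethoxy)benzene | COCOc1ccc(Br)cc1I | intermediate
3 | methyl (2S)-oxirane-2-carboxylate (methyl (S)-glycidate) | COC(=O)[C@@H]1CO1 | starting material
4 | [5-bromo-2-(methoxymethoxy)phenyl]magnesium chloride | COCOc1ccc(Br)cc1[Mg]Cl | intermediate
5 | chloromagnesium alkoxide of methyl (2S)-3-[5-bromo-2-(methoxymethoxy)phenyl]-2-hydroxypropanoate | COCOc1ccc(Br)cc1C[C@H](O[Mg]Cl)C(=O)OC | intermediate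
6 | (2S)-1-[5-bromo-2-(methoxymethoxy)phenyl]-3-methylbutane-2,3-diol | COCOc1ccc(Br)cc1C[C@H](O)C(C)(C)O | intermediate
7 | (2S)-1-(5-bromo-2-hydroxyphenyl)-3-methylbutane-2,3-diol | Oc1ccc(Br)cc1C[C@H](O)C(C)(C)O | intermediate
8 | (3S)-6-bromo-2,2-dimethyl-3,4-dihydro-2H-chromen-3-ol | Brc1ccc2c(c1)C[C@H](O)C(C)(C)O2 | intermediate
9 | lithium (3S)-6-lithio-2,2-dimethyl-3,4-dihydro-2H-chromen-3-olate | [Li]c1ccc2c(c1)C[C@H](O[Li])C(C)(C)O2 | intermediate
10 | [(3S)-3-(lithiooxy)-2,2-dimethyl-3,4-dihydro-2H-chromen-6-yl]magnesium bromide | Br[Mg]c1ccc2c(c1)C[C@H](O[Li])C(C)(C)O2 | intermediate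
11 | methyl (2S)-2-hydroxy-3-[(3S)-3-hydroxy-2,2-dimethyl-3,4-dihydro-2H-chromen-6-yl]propanoate | COC(=O)[C@@H](O)Cc1ccc2c(c1)C[C@H](O)C(C)(C)O2 | intermediate
12 | methyl (2S)-2-(benzyloxy)-3-[(3S)-3-(benzyloxy)-2,2-dimethyl-3,4-dihydro-2H-chromen-6-yl]propanoate (C2 drawn as (S); erased in step 9) | COC(=O)[C@@H](OCc1ccccc1)Cc1ccc2c(c1)C[C@H](OCc1ccccc1)C(C)(C)O2 | intermediate
13 | (2S)-2-(benzyloxy)-3-[(3S)-3-(benzyloxy)-2,2-dimethyl-3,4-dihydro-2H-chromen-6-yl]propanoic acid (C2 drawn as (S); erased in step 9) | OC(=O)[C@@H](OCc1ccccc1)Cc1ccc2c(c1)C[C@H](OCc1ccccc1)C(C)(C)O2 | intermediate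
14 | methyl (3R)-3-hydroxybutanoate | C[C@@H](O)CC(=O)OC | starting material
15 | methyl (3R)-3-[(triethylsilyl)oxy]butanoate | C[C@@H](O[Si](CC)(CC)CC)CC(=O)OC | intermediate
16 | 4-(benzyloxy)benzaldehyde | O=Cc1ccc(OCc2ccccc2)cc1 | starting material
17 | lithium enolate of 15 (enolate geometry not specified) | C[C@@H](O[Si](CC)(CC)CC)C=C(O[Li])OC | intermediate
18 | methyl (3R)-2-{[4-(benzyloxy)phenyl](lithiooxy)methyl}-3-[(triethylsilyl)oxy]butanoate (lithium aldolate; two new centres as a mixture) | C[C@@H](O[Si](CC)(CC)CC)C(C(=O)OC)C(O[Li])c1ccc(OCc2ccccc2)cc1 | intermediate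
19 | methyl (3R)-2-{[4-(benzyloxy)phenyl][(methanesulfonyl)oxy]methyl}-3-[(triethylsilyl)oxy]butanoate (mixture at the two new centres) | C[C@@H](O[Si](CC)(CC)CC)C(C(=O)OC)C(OS(C)(=O)=O)c1ccc(OCc2ccccc2)cc1 | intermediate
20 | methyl (2E)-3-[4-(benzyloxy)phenyl]-2-{(1R)-1-[(triethylsilyl)oxy]ethyl}prop-2-enoate | C[C@@H](O[Si](CC)(CC)CC)/C(C(=O)OC)=C\c1ccc(OCc2ccccc2)cc1 | intermediate
21 | methyl (2E)-3-[4-(benzyloxy)phenyl]-2-[(1R)-1-hydroxyethyl]prop-2-enoate | C[C@@H](O)/C(C(=O)OC)=C\c1ccc(OCc2ccccc2)cc1 | intermediate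
22 | (2R,3E)-4-[4-(benzyloxy)phenyl]-3-(methoxycarbonyl)but-3-en-2-yl (2S)-2-(benzyloxy)-3-[(3S)-3-(benzyloxy)-2,2-dimethyl-3,4-dihydro-2H-chromen-6-yl]propanoate | C[C@@H](OC(=O)[C@@H](OCc1ccccc1)Cc1ccc2c(c1)C[C@H](OCc1ccccc1)C(C)(C)O2)/C(C(=O)OC)=C\c1ccc(OCc2ccccc2)cc1 | intermediate
23 | (Z)-trimethylsilyl ketene acetal of 22 (OSiMe3 cis to OBn) | C[C@@H](O/C(O[Si](C)(C)C)=C(/OCc1ccccc1)Cc1ccc2c(c1)C[C@H](OCc1ccccc1)C(C)(C)O2)/C(C(=O)OC)=C\c1ccc(OCc2ccccc2)cc1 | intermediate
24 | trimethylsilyl (2R,3R,4Z)-2-(benzyloxy)-3-[4-(benzyloxy)phenyl]-2-{[(3S)-3-(benzyloxy)-2,2-dimethyl-3,4-dihydro-2H-chromen-6-yl]methyl}-4-(methoxycarbonyl)hex-4-enoate | C[Si](C)(C)OC(=O)[C@@](OCc1ccccc1)(Cc1ccc2c(c1)C[C@H](OCc1ccccc1)C(C)(C)O2)[C@H](c1ccc(OCc2ccccc2)cc1)/C(C(=O)OC)=C/C | intermediate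
25 | (2R,3R,4Z)-2-(benzyloxy)-3-[4-(benzyloxy)phenyl]-2-{[(3S)-3-(benzyloxy)-2,2-dimethyl-3,4-dihydro-2H-chromen-6-yl]methyl}-4-(methoxycarbonyl)hex-4-enoic acid | OC(=O)[C@@](OCc1ccccc1)(Cc1ccc2c(c1)C[C@H](OCc1ccccc1)C(C)(C)O2)[C@H](c1ccc(OCc2ccccc2)cc1)/C(C(=O)OC)=C/C | intermediate
26 | dimethyl (2R,3R,4Z)-2-(benzyloxy)-3-[4-(benzyloxy)phenyl]-2-{[(3S)-3-(benzyloxy)-2,2-dimethyl-3,4-dihydro-2H-chromen-6-yl]methyl}-4-ethylidenepentanedioate | COC(=O)[C@@](OCc1ccccc1)(Cc1ccc2c(c1)C[C@H](OCc1ccccc1)C(C)(C)O2)[C@H](c1ccc(OCc2ccccc2)cc1)/C(C(=O)OC)=C/C | intermediate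
27 | secondary ozonide (1,2,4-trioxolane) of 26 (new ring centres unspecified) | COC(=O)[C@@](OCc1ccccc1)(Cc1ccc2c(c1)C[C@H](OCc1ccccc1)C(C)(C)O2)[C@H](c1ccc(OCc2ccccc2)cc1)C1(C(=O)OC)OOC(C)O1 | intermediate
28 | dimethyl (2R,3S)-2-(benzyloxy)-3-[4-(benzyloxy)phenyl]-2-{[(3S)-3-(benzyloxy)-2,2-dimethyl-3,4-dihydro-2H-chromen-6-yl]methyl}-4-oxopentanedioate (C3 epimerisable; drawn as formed) | COC(=O)[C@@](OCc1ccccc1)(Cc1ccc2c(c1)C[C@H](OCc1ccccc1)C(C)(C)O2)[C@H](c1ccc(OCc2ccccc2)cc1)C(=O)C(=O)OC | intermediate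
29 | dimethyl (2R,3S)-2-hydroxy-2-{[(3S)-3-hydroxy-2,2-dimethyl-3,4-dihydro-2H-chromen-6-yl]methyl}-3-(4-hydroxyphenyl)-4-oxopentanedioate | COC(=O)[C@@](O)(Cc1ccc2c(c1)C[C@H](O)C(C)(C)O2)[C@H](c1ccc(O)cc1)C(=O)C(=O)OC | intermediate
30 | methyl (2R)-4-hydroxy-2-{[(3S)-3-hydroxy-2,2-dimethyl-3,4-dihydro-2H-chromen-6-yl]methyl}-3-(4-hydroxyphenyl)-5-oxo-2,5-dihydrofuran-2-carboxylate | COC(=O)[C@]1(Cc2ccc3c(c2)C[C@H](O)C(C)(C)O3)OC(=O)C(O)=C1c1ccc(O)cc1 | target

**Step count**
Total: 11 steps. Longest linear sequence: 9 steps (steps 1–5, then 8–11); steps 6–7 make fragment B.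

**Steps most likely to fail, with fallbacks**

Step 9 (Ireland–Claisen). The fully substituted ketene acetal 23 may form with imperfect (Z) geometry or rearrange sluggishly next to the aryl-substituted terminus, which would erode the chirality transfer. The fallback sets out from 22 and uses the polar manifold without a silyl trap. KN(SiMe3)2 in THF at −78 °C gives the chelated enolate, which adds intramolecularly in a Michael sense to the arylidene ester (same C–C bond, six-membered ring) to give, on cold protonation, the δ-lactone F1. Treatment of the δ-lactone F1 with KOtBu in THF at 0 °C opens it by E1cB expulsion of the ring carboxylate (either ethylidene geometry serves). This comes back to the route at acid 25, which is methylated as in step 9.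

Step 3 (cycloetherification). The tertiary cation next to a free carbinol can undergo a pinacol-type hydride shift to a ketone instead of being trapped by the phenol. The fallback sets out from 6. Ac2O and pyridine acylate only the secondary hydroxyl to give the secondary acetate F2. Wet CF3CO2H in CH2Cl2 then cleaves the acetal and ionises the tertiary alcohol; the neighbouring acetoxy group bridges the cation and blocks the hydride shift, and the phenol closes the ring at the tertiary carbon with the secondary C–O bond intact, giving the chromanyl acetate F3. K2CO3 in MeOH removes the acetate and the route is rejoined at 8.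

Step 10 (ozonolysis). Ozone may attack the electron-rich aryl and benzyl ethers before the hindered, electron-poor ethylidene ester. The fallback sets out from 26 and replaces ozone by a two-stage cleavage: catalytic OsO4 with N-methylmorpholine N-oxide in acetone/H2O gives the diol F4, and NaIO4 in THF/H2O cleaves the diol F4 to the keto diester, rejoining the route at 28.

Further compounds
F1 | step 9 | methyl (3R,4S,6R)-3-(benzyloxy)-4-[4-(benzyloxy)phenyl]-3-{[(3S)-3-(benzyloxy)-2,2-dimethyl-3,4-dihydro-2H-chromen-6-yl]methyl}-6-methyl-2-oxooxane-5-carboxylate (δ-lactone; C5 unspecified) | C[C@H]1OC(=O)[C@@](OCc2ccccc2)(Cc2ccc3c(c2)C[C@H](OCc2ccccc2)C(C)(C)O3)[C@H](c2ccc(OCc3ccccc3)cc2)C1C(=O)OC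
F2 | step 3 | (2S)-1-[5-bromo-2-(methoxymethoxy)phenyl]-3-hydroxy-3-methylbutan-2-yl acetate | COCOc1ccc(Br)cc1C[C@H](OC(C)=O)C(C)(C)O
F3 | step 3 | (3S)-6-bromo-2,2-dimethyl-3,4-dihydro-2H-chromen-3-yl acetate | Brc1ccc2c(c1)C[C@H](OC(C)=O)C(C)(C)O2
F4 | step 10 | dimethyl (2R,3R)-2-(benzyloxy)-3-[4-(benzyloxy)phenyl]-2-{[(3S)-3-(benzyloxy)-2,2-dimethyl-3,4-dihydro-2H-chromen-6-yl]methyl}-4-hydroxy-4-(1-hydroxyethyl)pentanedioate (two new carbinol centres unspecified) | COC(=O)[C@@](OCc1ccccc1)(Cc1ccc2c(c1)C[C@H](OCc1ccccc1)C(C)(C)O2)[C@H](c1ccc(OCc2ccccc2)cc1)C(O)(C(=O)OC)C(C)O
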